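## Retrosynthetic overview
1. The last step is hydrogenolysis of four benzyl ethers. Before it, the ester C–O bond is cut with inversion into an (S)-secondary mesylate and a caesium resorcylate.
2. The free carbinol is (S) and the esterified one is (R), so both halves come from one (S)-alcohol, an 11-arylundecan-4-ol. The acid half is that same alcohol after ring bromination and Br/Li exchange with CO2.
3. The (S)-alcohol comes from 3,5-bis(benzyloxy)benzyl bromide and a C10 Grignard reagent (Cu-catalysed sp3–sp3 coupling), followed by carbamate cleavage.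
4. The key bond is C4–C5 of the C10 piece. An enantioenriched α-lithiated butyl carbamate (the oxygen-bearing carbon used as a carbanion, a d1 synthon) attacks a primary alkyl iodide. Two natural acceptor carbons are joined and the stereocentre is set in the same operation.
5. No ring is formed; both benzene rings are bought.

Assumption: CIP analysis of the SMILES gives (8S) for the free carbinol and (4R) for the esterified carbinol. (+)-Sparteine is taken as a purchasable, recoverable ligand.

## Route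

Step 1
Reactants: 1 butan-1-ol
Product: 2 butyl N,N-diisopropylcarbamate
Conditions: iPr2NCOCl (1.1 equiv), Et3N (1.3 equiv), CH2Cl2, reflux, 24 h
Reagents that add atoms: N,N-diisopropylcarbamoyl chloride, CC(C)N(C(C)C)C(=O)Cl
Why: Carbamoylation (nucleophilic acyl substitution) of a primary alcohol; the bulky diisopropylamide shields the carbonyl from s-BuLi and later directs and stabilises α-lithiation.

Step 2 (key step)
Reactants: 2 butyl N,N-diisopropylcarbamate; 3 1-chloro-6-iodohexane
Product: 5 (4S)-10-chlorodecan-4-yl N,N-diisopropylcarbamate, via (R)-1-lithiobutyl N,N-diisopropylcarbamate (+)-sparteine complex 4 (not isolated)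
Conditions: s-BuLi (1.1 equiv), (+)-sparteine (1.15 equiv), Et2O, −78 °C, 5 h; then 3 (2.5 equiv), −78 °C → −30 °C, 14 h; MeOH quench
Reagents that add atoms: none
Why: Proposed new method: the Hoppe asymmetric deprotonation, in which s-BuLi/(+)-sparteine removes the pro-R hydrogen to give the configurationally stable, dipole-stabilised carbanion 4 (typically ≥95:5 er), is established, and what is extended is its retentive SE2 trapping, known for MeI and closest in type to the alkylation of α-alkoxyalkyllithiums by primary halides, to an unactivated primary iodide, so that the oxygen-bearing carbon (by nature an acceptor) attacks the equally electrophilic C–I carbon as a donor (SN2 at iodide far outruns chloride, and I/Li exchange is uphill because 4 is the more stabilised carbanion) and the (S) centre is fixed in this one bond formation.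

Step 3
Reactants: 5 (4S)-10-chlorodecan-4-yl N,N-diisopropylcarbamate; 6 3,5-bis(benzyloxy)benzyl bromide
Product: 9 (4S)-11-[3,5-bis(benzyloxy)phenyl]undecan-4-ol, via alkylmagnesium chloride 7 (not isolated), via coupled carbamate 8 (not isolated)
Conditions: Mg (I2-activated), THF, reflux, 3 h; then Li2CuCl4 (3 mol %), 6 (1.1 equiv), −10 °C → rt, 4 h; then LiAlH4 (4 equiv), same flask, reflux, 16 h; H2O/NaOH work-up
Reagents that add atoms: none
Why: Kochi-type Li2CuCl4-catalysed sp3–sp3 cross-coupling of a primary alkyl Grignard reagent with a reactive benzylic bromide (the hindered carbamate ignores RMgCl), followed in the same THF solution by hydride cleavage of the carbamate at its acyl C–O bond, which leaves the C4–O bond and the (S) centre untouched.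

Step 4
Reactants: 9 (4S)-11-[3,5-bis(benzyloxy)phenyl]undecan-4-ol
Product: 10 (4S)-11-[3,5-bis(benzyloxy)phenyl]undecan-4-yl methanesulfonate
Conditions: MsCl (1.3 equiv), Et3N (1.8 equiv), CH2Cl2, 0 °C, 1 h
Reagents that add atoms: methanesulfonyl chloride, CS(=O)(=O)Cl
Why: O-Sulfonylation of a secondary alcohol; the C–O bond is not broken, so the (S) configuration is retained.

Step 5
Reactants: 9 (4S)-11-[3,5-bis(benzyloxy)phenyl]undecan-4-ol
Product: 11 (4S)-11-[3,5-bis(benzyloxy)-2-bromophenyl]undecan-4-ol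
Conditions: NBS (1.0 equiv), CH2Cl2, −20 → 0 °C, dark, 1 h
Reagents that add atoms: N-bromosuccinimide, O=C1CCC(=O)N1Br
Why: Electrophilic aromatic bromination goes para to one benzyloxy group and ortho to the other, next to the alkyl chain, as with 3,5-dialkoxytoluenes, while one equivalent in the cold and dark avoids dibromination, benzylic radical bromination and alcohol oxidation.

Step 6
Reactants: 11 (4S)-11-[3,5-bis(benzyloxy)-2-bromophenyl]undecan-4-ol
Product: 14 2,4-bis(benzyloxy)-6-[(8S)-8-hydroxyundecyl]benzoic acid, via aryllithium lithium alkoxide 12 (not isolated), via dilithium carboxylate alkoxide 13 (not isolated)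
Conditions: n-BuLi (2.2 equiv), THF, −78 °C, 20 min; CO2 (dry gas), −78 → 0 °C; 1 M HCl
Reagents that add atoms: carbon dioxide, O=C=O
Why: Bromine–lithium exchange and carboxylation, in which the first equivalent of n-BuLi masks the hydroxyl as its alkoxide (any O-carbonate falls off on acidification) and the short time at −78 °C forestalls proton transfer from the ortho benzyloxy CH2.

Step 7
Reactants: 14 2,4-bis(benzyloxy)-6-[(8S)-8-hydroxyundecyl]benzoic acid; 10 (4S)-11-[3,5-bis(benzyloxy)phenyl]undecan-4-yl methanesulfonate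
Product: 16 (4R)-11-[3,5-bis(benzyloxy)phenyl]undecan-4-yl 2,4-bis(benzyloxy)-6-[(8S)-8-hydroxyundecyl]benzoate, via caesium carboxylate 15 (not isolated)
Conditions: Cs2CO3 (0.55 equiv), DMF, rt, 30 min; then 10 (1.1 equiv), 60 °C, 36 h
Reagents that add atoms: none
Why: Caesium carboxylate SN2 displacement of a secondary mesylate with inversion (S → R), in which only the pre-activated alcohol can react so the free 8-hydroxyl of the acid needs no protection, and O-alkylation bypasses attack at the hindered di-ortho-substituted carbonyl.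

Step 8
Reactants: 16 (4R)-11-[3,5-bis(benzyloxy)phenyl]undecan-4-yl 2,4-bis(benzyloxy)-6-[(8S)-8-hydroxyundecyl]benzoate
Product: 17 (4R)-11-(3,5-dihydroxyphenyl)undecan-4-yl 2,4-dihydroxy-6-[(8S)-8-hydroxyundecyl]benzoate (target)
Conditions: H2 (1 atm), 10% Pd/C, EtOAc–EtOH, rt, 6 h
Reagents that add atoms: none
Why: Catalytic hydrogenolysis of four aryl benzyl ethers; the secondary alkyl ester, the secondary alcohol and both stereocentres carry no benzylic C–O bond and are inert.

## Compound list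
1 | butan-1-ol | CCCCO | starting material
2 | butyl N,N-diisopropylcarbamate | CCCCOC(=O)N(C(C)C)C(C)C | intermediate
3 | 1-chloro-6-iodohexane | ClCCCCCCI | starting material
4 | (R)-1-lithiobutyl N,N-diisopropylcarbamate, (+)-sparteine complex (ligand omitted from SMILES) | CCC[C@H](OC(=O)N(C(C)C)C(C)C)[Li] | intermediate (not isolated)
5 | (4S)-10-chlorodecan-4-yl N,N-diisopropylcarbamate | CCC[C@H](OC(=O)N(C(C)C)C(C)C)CCCCCCCl | intermediate
6 | 3,5-bis(benzyloxy)benzyl bromide | BrCc1cc(OCc2ccccc2)cc(OCc2ccccc2)c1 | starting material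
7 | (7S)-7-[(diisopropylcarbamoyl)oxy]decylmagnesium chloride | CCC[C@H](OC(=O)N(C(C)C)C(C)C)CCCCCC[Mg]Cl | intermediate (not isolated)
8 | (4S)-11-[3,5-bis(benzyloxy)phenyl]undecan-4-yl N,N-diisopropylcarbamate | CCC[C@H](OC(=O)N(C(C)C)C(C)C)CCCCCCCc1cc(OCc2ccccc2)cc(OCc2ccccc2)c1 | intermediate (not isolated)
9 | (4S)-11-[3,5-bis(benzyloxy)phenyl]undecan-4-ol | CCC[C@H](O)CCCCCCCc1cc(OCc2ccccc2)cc(OCc2ccccc2)c1 | intermediate
10 | (4S)-11-[3,5-bis(benzyloxy)phenyl]undecan-4-yl methanesulfonate | CCC[C@H](OS(C)(=O)=O)CCCCCCCc1cc(OCc2ccccc2)cc(OCc2ccccc2)c1 | intermediate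
11 | (4S)-11-[3,5-bis(benzyloxy)-2-bromophenyl]undecan-4-ol | CCC[C@H](O)CCCCCCCc1cc(OCc2ccccc2)cc(OCc2ccccc2)c1Br | intermediate
12 | lithium (4S)-11-[3,5-bis(benzyloxy)-2-lithiophenyl]undecan-4-olate | CCC[C@H](O[Li])CCCCCCCc1cc(OCc2ccccc2)cc(OCc2ccccc2)c1[Li] | intermediate (not isolated)
13 | dilithium salt (carboxylate and alkoxide) of 14 | CCC[C@H](O[Li])CCCCCCCc1cc(OCc2ccccc2)cc(OCc2ccccc2)c1C(=O)O[Li] | intermediate (not isolated)
14 | 2,4-bis(benzyloxy)-6-[(8S)-8-hydroxyundecyl]benzoic acid | CCC[C@H](O)CCCCCCCc1cc(OCc2ccccc2)cc(OCc2ccccc2)c1C(=O)O | intermediate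
15 | caesium 2,4-bis(benzyloxy)-6-[(8S)-8-hydroxyundecyl]benzoate | CCC[C@H](O)CCCCCCCc1cc(OCc2ccccc2)cc(OCc2ccccc2)c1C(=O)[O-].[Cs+] | intermediate (not isolated)
16 | (4R)-11-[3,5-bis(benzyloxy)phenyl]undecan-4-yl 2,4-bis(benzyloxy)-6-[(8S)-8-hydroxyundecyl]benzoate | CCC[C@H](O)CCCCCCCc1cc(OCc2ccccc2)cc(OCc2ccccc2)c1C(=O)O[C@H](CCC)CCCCCCCc1cc(OCc2ccccc2)cc(OCc2ccccc2)c1 | intermediate
17 | (4R)-11-(3,5-dihydroxyphenyl)undecan-4-yl 2,4-dihydroxy-6-[(8S)-8-hydroxyundecyl]benzoate | CCC[C@H](O)CCCCCCCc1cc(O)cc(O)c1C(=O)O[C@H](CCC)CCCCCCCc1cc(O)cc(O)c1 | target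

## Count and risks
Total step count: 8.
Longest linear sequence: 7 (steps 1, 2, 3, 5, 6, 7, 8); step 4 is a one-step branch from 9.

**Step 2.**
- Risk: SN2 attack of the sparteine-bound carbanion 4 on a primary iodide may be too slow below −30 °C, giving protonation back to 2 or E2 on 3. It may also run partly by electron transfer and lose er.
- Fallback: it sets out from 2 and 6 and comes back at 9.
- 6-Bromohex-1-ene and Mg give hex-5-en-1-ylmagnesium bromide F1. F1 is coupled with 6 (Li2CuCl4 cat., THF) to 1,3-bis(benzyloxy)-5-(hept-6-en-1-yl)benzene F2.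
- Hydroboration with pinacolborane ([Ir(cod)Cl]2, dppm) gives the primary pinacol boronic ester F3.
- Carbanion 4, made from 2 exactly as in step 2, is then captured at boron instead of carbon. It adds to F3 with retention to give the lithium boronate complex F4.
- On warming with MgBr2·OEt2, F4 undergoes a stereospecific 1,2-metallate shift (the alkyl group migrates anti to the leaving carbamate) to the secondary pinacol boronic ester F5.
- H2O2/NaOH oxidises the C–B bond with retention to 9.

**Step 3.**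
- Risk: chloride 5 may be reluctant to insert Mg, or Wurtz and bibenzyl homocoupling may consume 6.
- Fallback: it sets out from 5 and comes back at 8.
- NaI in acetone turns 5 into (4S)-10-iododecan-4-yl N,N-diisopropylcarbamate F6. PPh3 in refluxing MeCN then gives the phosphonium iodide F7.
- NaN(SiMe3)2 in THF at −78 °C gives the ylide F8. Wittig olefination of commercial 3,5-bis(benzyloxy)benzaldehyde gives the (Z)-styrene F9; the E/Z ratio is irrelevant.
- Diimide (TsNHNH2, NaOAc, aqueous DME, reflux) saturates the alkene without touching the benzyl ethers and delivers 8. 8 is cleaved with LiAlH4 as in step 3.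

**Step 7.**
- Risk: E2 elimination of mesylate 10, or sluggish displacement by the hindered carboxylate.
- Fallback: it sets out from 11 and 9 and comes back at 16.
- TBSCl/imidazole converts 11 into the silyl ether bromide F10. n-BuLi (1.1 equiv, −78 °C) gives the aryllithium F11, CO2 gives the lithium carboxylate F12, and acidification gives the silyl-protected acid F13.
- With its own hydroxyl now blocked, F13 is esterified with the free alcohol 9 under Mitsunobu conditions (PPh3, DIAD, toluene, 0 °C → rt). This proceeds with inversion at C4 of 9 and gives the silyl-protected ester F14.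
- HF·pyridine in THF removes the silyl group and gives 16.

## Further compounds
F1 | step 2 | hex-5-en-1-ylmagnesium bromide | C=CCCCC[Mg]Br
F2 | step 2 | 1,3-bis(benzyloxy)-5-(hept-6-en-1-yl)benzene | C=CCCCCCc1cc(OCc2ccccc2)cc(OCc2ccccc2)c1
F3 | step 2 | 2-{7-[3,5-bis(benzyloxy)phenyl]heptyl}-4,4,5,5-tetramethyl-1,3,2-dioxaborolane | CC1(C)OB(CCCCCCCc2cc(OCc3ccccc3)cc(OCc3ccccc3)c2)OC1(C)C
F4 | step 2 | lithium boronate complex of F3 with (R)-1-[(diisopropylcarbamoyl)oxy]butyl on boron | CCC[C@H](OC(=O)N(C(C)C)C(C)C)[B-]1(CCCCCCCc2cc(OCc3ccccc3)cc(OCc3ccccc3)c2)OC(C)(C)C(C)(C)O1.[Li+]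
F5 | step 2 | 2-{(4S)-11-[3,5-bis(benzyloxy)phenyl]undecan-4-yl}-4,4,5,5-tetramethyl-1,3,2-dioxaborolane | CCC[C@H](B1OC(C)(C)C(C)(C)O1)CCCCCCCc1cc(OCc2ccccc2)cc(OCc2ccccc2)c1
F6 | step 3 | (4S)-10-iododecan-4-yl N,N-diisopropylcarbamate | CCC[C@H](OC(=O)N(C(C)C)C(C)C)CCCCCCI
F7 | step 3 | {(7S)-7-[(diisopropylcarbamoyl)oxy]decyl}triphenylphosphonium iodide | CCC[C@H](OC(=O)N(C(C)C)C(C)C)CCCCCC[P+](c1ccccc1)(c1ccccc1)c1ccccc1.[I-]
F8 | step 3 | {(7S)-7-[(diisopropylcarbamoyl)oxy]decylidene}triphenylphosphorane | CCC[C@H](OC(=O)N(C(C)C)C(C)C)CCCCCC=P(c1ccccc1)(c1ccccc1)c1ccccc1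
F9 | step 3 | (4S,10Z)-11-[3,5-bis(benzyloxy)phenyl]undec-10-en-4-yl N,N-diisopropylcarbamate | CCC[C@H](OC(=O)N(C(C)C)C(C)C)CCCCC/C=C\c1cc(OCc2ccccc2)cc(OCc2ccccc2)c1
F10 | step 7 | {[(4S)-11-[3,5-bis(benzyloxy)-2-bromophenyl]undecan-4-yl]oxy}(tert-butyl)dimethylsilane | CCC[C@H](O[Si](C)(C)C(C)(C)C)CCCCCCCc1cc(OCc2ccccc2)cc(OCc2ccccc2)c1Br
F11 | step 7 | 2,4-bis(benzyloxy)-6-[(8S)-8-(tert-butyldimethylsilyloxy)undecyl]phenyllithium | CCC[C@H](O[Si](C)(C)C(C)(C)C)CCCCCCCc1cc(OCc2ccccc2)cc(OCc2ccccc2)c1[Li]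
F12 | step 7 | lithium 2,4-bis(benzyloxy)-6-[(8S)-8-(tert-butyldimethylsilyloxy)undecyl]benzoate | CCC[C@H](O[Si](C)(C)C(C)(C)C)CCCCCCCc1cc(OCc2ccccc2)cc(OCc2ccccc2)c1C(=O)O[Li]
F13 | step 7 | 2,4-bis(benzyloxy)-6-[(8S)-8-(tert-butyldimethylsilyloxy)undecyl]benzoic acid | CCC[C@H](O[Si](C)(C)C(C)(C)C)CCCCCCCc1cc(OCc2ccccc2)cc(OCc2ccccc2)c1C(=O)O
F14 | step 7 | (4R)-11-[3,5-bis(benzyloxy)phenyl]undecan-4-yl 2,4-bis(benzyloxy)-6-[(8S)-8-(tert-butyldimethylsilyloxy)undecyl]benzoate | CCC[C@H](O[Si](C)(C)C(C)(C)C)CCCCCCCc1cc(OCc2ccccc2)cc(OCc2ccccc2)c1C(=O)O[C@H](CCC)CCCCCCCc1cc(OCc2ccccc2)cc(OCc2ccccc2)c1
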